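Ring B of the drimane core (drimane numbering) is cut into a C7=C8–C9=C10 diene and a C5=C6 dienophile joined by the C1–C4 chain, so that one intramolecular Diels–Alder reaction of an acyclic nitro-triene forms C6–C7 and the ring-fusion bond C5–C10, closes rings A and B at once and sets C5 and quaternary C10. The feature exploited is six-membered ring B, whose bond C5–C10 is shared with ring A. The precursor, built from (S)-pantolactone, carries an (E)-nitroalkene at C5=C6, a trans-acetonide on the C2,C3-diol and a tetrasubstituted 2-ethoxy-diene already bearing the umbelliferone ether; nitro later leaves as nitrite and the C8 ketone places the C7=C8 alkene.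

Key step: step 11

Remark: drimane numbering (C1–C12; C11 is the CH2O carbon, C12 the C8 methyl) is used for all intermediates, open-chain ones included; (S)-pantolactone is taken as purchasable in enantiopure form.

Step 1
Reactants: 1 (S)-pantolactone
Product: 2 (3S)-4,4-dimethyloxolane-2,3-diol (pantolactol; anomer mixture)
Conditions: i-Bu2AlH (2.3 equiv), CH2Cl2, −78 °C
Reagents that add atoms: none
Why: Partial reduction of the lactone to the lactol with i-Bu2AlH should stop at the aluminate that is stable at −78 °C, and the C3 carbinol centre is not touched.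

Step 2
Reactants: 2 (3S)-4,4-dimethyloxolane-2,3-diol; 3 propargyl bromide
Product: 4 (3S,4S)-2,2-dimethylhept-6-yne-1,3,4-triol
Conditions: In powder, THF/H2O (1:1), rt
Reagents that add atoms: none
Why: Barbier propargylation of the open hydroxy-aldehyde form (SE2' attack of the allenylindium species) should give the homopropargylic alcohol, with indium chelated between the free C3 hydroxyl and the aldehyde oxygen so that attack anti to quaternary C4 sets C2 syn (threo) to C3.

Step 3
Reactants: 4 (3S,4S)-2,2-dimethylhept-6-yne-1,3,4-triol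
Product: 5 2-[(4S,5S)-2,2-dimethyl-5-(prop-2-yn-1-yl)-1,3-dioxolan-4-yl]-2-methylpropan-1-ol
Conditions: 2,2-dimethoxypropane, camphorsulfonic acid (cat.), acetone, rt; aq. NaHCO3
Reagents that add atoms: 2,2-dimethoxypropane, COC(C)(C)OC
Why: Acid-catalysed transketalisation under thermodynamic control should favour the five-membered trans-dioxolane on the vicinal threo diol over a 1,3-dioxane through the neopentyl primary hydroxyl, which stays free.

Step 4
Reactants: 5 2-[(4S,5S)-2,2-dimethyl-5-(prop-2-yn-1-yl)-1,3-dioxolan-4-yl]-2-methylpropan-1-ol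
Product: 7 methyl 4-[(4S,5S)-5-{1-[(methoxycarbonyl)oxy]-2-methylpropan-2-yl}-2,2-dimethyl-1,3-dioxolan-4-yl]but-2-ynoate, via dilithium alkoxide acetylide 6 (not isolated)
Conditions: n-BuLi (2.2 equiv), THF, −78 °C; then ClCO2Me (2.5 equiv), −78 to 0 °C
Reagents that add atoms: methyl chloroformate, COC(=O)Cl
Why: Double deprotonation (O–H and alkyne C–H) and double acylation should give the ynoate by C-acylation of the acetylide and at the same time cap the primary hydroxyl as a methyl carbonate that shields it in step 5.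

Step 5
Reactants: 7 methyl 4-[(4S,5S)-5-{1-[(methoxycarbonyl)oxy]-2-methylpropan-2-yl}-2,2-dimethyl-1,3-dioxolan-4-yl]but-2-ynoate
Product: 9 methyl (2E)-2-iodo-4-[(4S,5S)-5-{1-[(methoxycarbonyl)oxy]-2-methylpropan-2-yl}-2,2-dimethyl-1,3-dioxolan-4-yl]-3-methylbut-2-enoate, via lithium alkenyl(methyl)cuprate 8 (not isolated)
Conditions: Me2CuLi (1.3 equiv, from MeLi and CuI), THF, −78 °C; then I2, THF, −78 °C
Reagents that add atoms: lithium dimethylcuprate, [Li+].C[Cu-]C; iodine, II
Why: syn-Carbocupration of the ynoate puts the methyl on C10 and copper on C9 cis to it, and iodinolysis of the configurationally stable alkenylcopper at −78 °C proceeds with retention, which fixes the tetrasubstituted C9=C10 geometry (methyl cis to the future C8, tether cis to C11).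

Step 6
Reactants: 9 methyl (2E)-2-iodo-4-[(4S,5S)-5-{1-[(methoxycarbonyl)oxy]-2-methylpropan-2-yl}-2,2-dimethyl-1,3-dioxolan-4-yl]-3-methylbut-2-enoate
Product: 10 (2E)-4-[(4S,5S)-5-(1-hydroxy-2-methylpropan-2-yl)-2,2-dimethyl-1,3-dioxolan-4-yl]-2-iodo-3-methylbut-2-en-1-ol
Conditions: i-Bu2AlH (6 equiv), CH2Cl2, −78 to −20 °C
Reagents that add atoms: none
Why: i-Bu2AlH should reduce the conjugated ester to the allylic alcohol (1,2-reduction, alkenyl iodide untouched) and cleave the methyl carbonate reductively, so the temporary protecting group leaves in the same operation.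

Step 7
Reactants: 10 (2E)-4-[(4S,5S)-5-(1-hydroxy-2-methylpropan-2-yl)-2,2-dimethyl-1,3-dioxolan-4-yl]-2-iodo-3-methylbut-2-en-1-ol; 11 umbelliferone
Product: 12 7-{[(2E)-4-[(4S,5S)-5-(1-hydroxy-2-methylpropan-2-yl)-2,2-dimethyl-1,3-dioxolan-4-yl]-2-iodo-3-methylbut-2-en-1-yl]oxy}-2H-chromen-2-one
Conditions: PPh3, diisopropyl azodicarboxylate, THF, 0 °C to rt
Reagents that add atoms: none
Why: Mitsunobu etherification by SN2 displacement at the primary allylic carbon C11 with the acidic phenol (pKa about 7.7) should be chemoselective, because the neopentyl C5 oxyphosphonium cannot be displaced and reverts to the alcohol on work-up.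

Step 8
Reactants: 12 7-{[(2E)-4-[(4S,5S)-5-(1-hydroxy-2-methylpropan-2-yl)-2,2-dimethyl-1,3-dioxolan-4-yl]-2-iodo-3-methylbut-2-en-1-yl]oxy}-2H-chromen-2-one; 13 tributyl(1-ethoxyethenyl)stannane
Product: 14 7-{[(2E)-2-(1-ethoxyethenyl)-4-[(4S,5S)-5-(1-hydroxy-2-methylpropan-2-yl)-2,2-dimethyl-1,3-dioxolan-4-yl]-3-methylbut-2-en-1-yl]oxy}-2H-chromen-2-one
Conditions: Pd(PPh3)4 (5 mol%), CuI (10 mol%), CsF (2 equiv), DMF, 45 °C; chromatography on Et3N-deactivated silica
Reagents that add atoms: none
Why: Stille coupling of the alkenyl iodide with retention of configuration, accelerated at the hindered centre by CuI and CsF, should install C7 and C8 as a 2-ethoxy-diene whose C10 terminus carries the methyl inside and the tether outside.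

Step 9
Reactants: 14 7-{[(2E)-2-(1-ethoxyethenyl)-4-[(4S,5S)-5-(1-hydroxy-2-methylpropan-2-yl)-2,2-dimethyl-1,3-dioxolan-4-yl]-3-methylbut-2-en-1-yl]oxy}-2H-chromen-2-one
Product: 15 2-[(4S,5S)-5-{(2E)-3-(1-ethoxyethenyl)-2-methyl-4-[(2-oxo-2H-chromen-7-yl)oxy]but-2-en-1-yl}-2,2-dimethyl-1,3-dioxolan-4-yl]-2-methylpropanal
Conditions: SO3·pyridine, DMSO, i-Pr2NEt, CH2Cl2, 0 °C
Reagents that add atoms: none
Why: Parikh–Doering oxidation of the neopentyl primary alcohol runs under basic conditions that spare the acid-labile enol ether and acetonide, and the aldehyde has no α-hydrogen, so it can neither epimerise nor eliminate.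

Step 10
Reactants: 15 2-[(4S,5S)-5-{(2E)-3-(1-ethoxyethenyl)-2-methyl-4-[(2-oxo-2H-chromen-7-yl)oxy]but-2-en-1-yl}-2,2-dimethyl-1,3-dioxolan-4-yl]-2-methylpropanal; 16 nitromethane
Product: 18 7-{[(2E)-4-{(4S,5S)-2,2-dimethyl-5-[(3E)-2-methyl-4-nitrobut-3-en-2-yl]-1,3-dioxolan-4-yl}-2-(1-ethoxyethenyl)-3-methylbut-2-en-1-yl]oxy}-2H-chromen-2-one, via nitroaldol 17 (not isolated)
Conditions: MeNO2 (solvent), tetramethylguanidine (10 mol%), 0 °C to rt; evaporate; then MsCl, Et3N, CH2Cl2, −20 to 0 °C
Reagents that add atoms: none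
Why: Henry (nitroaldol) addition to the non-enolisable aldehyde followed by mesylation and E1cB elimination should give the (E)-nitroalkene, which cannot tautomerise because C4 is quaternary.

Step 11
Reactants: 18 7-{[(2E)-4-{(4S,5S)-2,2-dimethyl-5-[(3E)-2-methyl-4-nitrobut-3-en-2-yl]-1,3-dioxolan-4-yl}-2-(1-ethoxyethenyl)-3-methylbut-2-en-1-yl]oxy}-2H-chromen-2-one
Product: 19 (2S,3S,5S,6R,10R)-8-ethoxy-2,3-(isopropylidenedioxy)-6-nitro-12-nordrim-8-en-11-yl 2-oxo-2H-chromen-7-yl ether (trans-fused; H-5 anti to the C10 methyl; nitro cis to H-5)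
Conditions: toluene (0.005 M), BHT (cat.), 80–100 °C
Reagents that add atoms: none
Why: Thermal concerted but asynchronous [4+2] cycloaddition in which the (E)-nitroalkene C5=C6 adds suprafacially to the s-cis 2-ethoxy-diene C7=C8–C9=C10, C5–C10 bonding running ahead of C6–C7. The closest known reaction type is the intramolecular Diels–Alder reaction of 1-nitro-1,7,9-decatrienes, with the nitroalkene used as an activated ethylene equivalent toward an oxygenated diene. Ring B closes as the cyclohexene of the cycloaddition and ring A closes in the fused mode as the six-membered ring that contains the C1–C4 tether, through a chair-like tether. The trans relation of H-5 and the C10 methyl follows from the diene geometry (tether outside, methyl inside on C10) combined with the endo orientation of nitro, which puts H-5 under the C9 substituent and quaternary C4 outside; the absolute sense is set by the trans-dioxolane, which can span only two equatorial C–O bonds and so allows a single chair, and C6 (nitro cis to H-5) follows from the (E)-alkene and is erased in step 12. The selectivity needed is fused over bridged regiochemistry and endo over exo closure: the four-atom tether enforces the first against the electronic preference of both partners (hence nitro, the strongest activating group, and high dilution), and the bulk at C4 and C9 should secure the second. The adduct is the C8=C9 enol ether, which carries the oxygen used later to place the C7=C8 double bond.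

Step 12
Reactants: 19 (2S,3S,5S,6R,10R)-8-ethoxy-2,3-(isopropylidenedioxy)-6-nitro-12-nordrim-8-en-11-yl 2-oxo-2H-chromen-7-yl ether
Product: 21 (2S,3S,5S,9R,10R)-2,3-(isopropylidenedioxy)-11-[(2-oxo-2H-chromen-7-yl)oxy]-12-nordrim-6-en-8-one, via β-nitro ketone 20 (not isolated)
Conditions: oxalic acid (5% aq.), THF, 0 °C; then Et3N (3 equiv), CH2Cl2, 0 °C
Reagents that add atoms: water, O
Why: Enol ether hydrolysis by C-protonation at C9 from the face opposite the axial C10 methyl (also the thermodynamic, equatorial placement of C11) should give the β-nitro ketone, from which E1cB loss of nitrite through the C7 enolate gives the conjugated enone, so the activating group leaves without a separate reduction.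

Step 13
Reactants: 21 (2S,3S,5S,9R,10R)-2,3-(isopropylidenedioxy)-11-[(2-oxo-2H-chromen-7-yl)oxy]-12-nordrim-6-en-8-one
Product: 23 (2S,3S,5S,9R,10R)-2,3-(isopropylidenedioxy)-11-[(2-oxo-2H-chromen-7-yl)oxy]-12-nordrim-7-en-8-yl trifluoromethanesulfonate, via lithium enolate 22 (not isolated)
Conditions: LiBH(s-Bu)3 (1.05 equiv), THF, −78 °C; then PhNTf2 (1.3 equiv), −78 to 0 °C
Reagents that add atoms: N-phenylbis(trifluoromethanesulfonimide), O=S(=O)(N(c1ccccc1)S(=O)(=O)C(F)(F)F)C(F)(F)F
Why: Conjugate reduction of the β-unsubstituted cyclohexenone (faster than hydride attack on the β-aryl-substituted coumarin lactone) should give the C7=C8 enolate regiospecifically, which is trapped as the enol triflate (reductive enolate trapping); C9 is never enolised, so the β-aryloxy unit and its configuration are kept.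

Step 14
Reactants: 23 (2S,3S,5S,9R,10R)-2,3-(isopropylidenedioxy)-11-[(2-oxo-2H-chromen-7-yl)oxy]-12-nordrim-7-en-8-yl trifluoromethanesulfonate
Product: 24 (2S,3S,5S,9R,10R)-2,3-(isopropylidenedioxy)drim-7-en-11-yl 2-oxo-2H-chromen-7-yl ether
Conditions: MeZnCl (2 equiv), Pd(PPh3)4 (5 mol%), THF, 50 °C
Reagents that add atoms: methylzinc chloride, C[Zn]Cl
Why: Negishi cross-coupling (oxidative addition of the enol triflate to zerovalent palladium, transmetalation from zinc, reductive elimination) should replace triflate by the C12 methyl with the double bond fixed at C7=C8, and methylzinc chloride does not add to the coumarin.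

Step 15
Reactants: 24 (2S,3S,5S,9R,10R)-2,3-(isopropylidenedioxy)drim-7-en-11-yl 2-oxo-2H-chromen-7-yl ether
Product: 25 7-{[(1R,4aS,6S,7S,8aR)-6,7-dihydroxy-2,5,5,8a-tetramethyl-1,4,4a,5,6,7,8,8a-octahydronaphthalen-1-yl]methoxy}-2H-chromen-2-one (target)
Conditions: AcOH/H2O (4:1), 40 °C
Reagents that add atoms: none
Why: Acid hydrolysis of the strained trans-fused dioxolane should release the trans-diequatorial 2,3-diol under conditions too mild to move the trisubstituted C7=C8 alkene or cleave the homoallylic aryl ether.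

Compound list
1 | (S)-pantolactone [(3S)-3-hydroxy-4,4-dimethyloxolan-2-one] | CC1(C)COC(=O)[C@H]1O | starting material
2 | (3S)-4,4-dimethyloxolane-2,3-diol (pantolactol; anomer mixture) | CC1(C)COC(O)[C@H]1O | intermediate
3 | propargyl bromide (3-bromoprop-1-yne) | C#CCBr | starting material
4 | (3S,4S)-2,2-dimethylhept-6-yne-1,3,4-triol | OCC(C)(C)[C@H](O)[C@@H](O)CC#C | intermediate
5 | 2-[(4S,5S)-2,2-dimethyl-5-(prop-2-yn-1-yl)-1,3-dioxolan-4-yl]-2-methylpropan-1-ol | OCC(C)(C)[C@H](OC(C)(C)O1)[C@@H]1CC#C | intermediate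
6 | dilithium alkoxide acetylide of 5 | [Li]OCC(C)(C)[C@H](OC(C)(C)O1)[C@@H]1CC#C[Li] | intermediate
7 | methyl 4-[(4S,5S)-5-{1-[(methoxycarbonyl)oxy]-2-methylpropan-2-yl}-2,2-dimethyl-1,3-dioxolan-4-yl]but-2-ynoate | COC(=O)OCC(C)(C)[C@H](OC(C)(C)O1)[C@@H]1CC#CC(=O)OC | intermediate
8 | lithium alkenyl(methyl)cuprate from 7 (Cu on C9, cis to the new C10 methyl) | COC(=O)OCC(C)(C)[C@H](OC(C)(C)O1)[C@@H]1C/C(C)=C(/[Cu-]C)C(=O)OC.[Li+] | intermediate
9 | methyl (2E)-2-iodo-4-[(4S,5S)-5-{1-[(methoxycarbonyl)oxy]-2-methylpropan-2-yl}-2,2-dimethyl-1,3-dioxolan-4-yl]-3-methylbut-2-enoate | COC(=O)OCC(C)(C)[C@H](OC(C)(C)O1)[C@@H]1C/C(C)=C(/I)C(=O)OC | intermediate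
10 | (2E)-4-[(4S,5S)-5-(1-hydroxy-2-methylpropan-2-yl)-2,2-dimethyl-1,3-dioxolan-4-yl]-2-iodo-3-methylbut-2-en-1-ol | OCC(C)(C)[C@H](OC(C)(C)O1)[C@@H]1C/C(C)=C(/I)CO | intermediate
11 | umbelliferone (7-hydroxy-2H-chromen-2-one) | Oc1ccc2ccc(=O)oc2c1 | starting material
12 | 7-{[(2E)-4-[(4S,5S)-5-(1-hydroxy-2-methylpropan-2-yl)-2,2-dimethyl-1,3-dioxolan-4-yl]-2-iodo-3-methylbut-2-en-1-yl]oxy}-2H-chromen-2-one | OCC(C)(C)[C@H](OC(C)(C)O1)[C@@H]1C/C(C)=C(/I)COc1ccc2ccc(=O)oc2c1 | intermediate
13 | tributyl(1-ethoxyethenyl)stannane | CCCC[Sn](CCCC)(CCCC)C(=C)OCC | starting material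
14 | 7-{[(2E)-2-(1-ethoxyethenyl)-4-[(4S,5S)-5-(1-hydroxy-2-methylpropan-2-yl)-2,2-dimethyl-1,3-dioxolan-4-yl]-3-methylbut-2-en-1-yl]oxy}-2H-chromen-2-one | OCC(C)(C)[C@H](OC(C)(C)O1)[C@@H]1C/C(C)=C(/C(=C)OCC)COc1ccc2ccc(=O)oc2c1 | intermediate
15 | 2-[(4S,5S)-5-{(2E)-3-(1-ethoxyethenyl)-2-methyl-4-[(2-oxo-2H-chromen-7-yl)oxy]but-2-en-1-yl}-2,2-dimethyl-1,3-dioxolan-4-yl]-2-methylpropanal | O=CC(C)(C)[C@H](OC(C)(C)O1)[C@@H]1C/C(C)=C(/C(=C)OCC)COc1ccc2ccc(=O)oc2c1 | intermediate
16 | nitromethane | C[N+](=O)[O-] | starting material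
17 | nitroaldol of 15 (C5 hydroxy, C6 nitro; both C5 epimers) | OC(C[N+](=O)[O-])C(C)(C)[C@H](OC(C)(C)O1)[C@@H]1C/C(C)=C(/C(=C)OCC)COc1ccc2ccc(=O)oc2c1 | intermediate
18 | 7-{[(2E)-4-{(4S,5S)-2,2-dimethyl-5-[(3E)-2-methyl-4-nitrobut-3-en-2-yl]-1,3-dioxolan-4-yl}-2-(1-ethoxyethenyl)-3-methylbut-2-en-1-yl]oxy}-2H-chromen-2-one (nitro-triene) | [O-][N+](=O)/C=C/C(C)(C)[C@H](OC(C)(C)O1)[C@@H]1C/C(C)=C(/C(=C)OCC)COc1ccc2ccc(=O)oc2c1 | intermediate
19 | (2S,3S,5S,6R,10R)-8-ethoxy-2,3-(isopropylidenedioxy)-6-nitro-12-nordrim-8-en-11-yl 2-oxo-2H-chromen-7-yl ether (trans-fused; nitro cis to H-5) | CCOC=1C[C@@H]([N+](=O)[O-])[C@@H]2C(C)(C)[C@H](OC(C)(C)O3)[C@@H]3C[C@@]2(C)C=1COc1ccc2ccc(=O)oc2c1 | intermediate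
20 | (2S,3S,5S,6R,9R,10R)-2,3-(isopropylidenedioxy)-6-nitro-11-[(2-oxo-2H-chromen-7-yl)oxy]-12-nordriman-8-one (β-nitro ketone) | O=C1C[C@@H]([N+](=O)[O-])[C@@H]2C(C)(C)[C@H](OC(C)(C)O3)[C@@H]3C[C@@]2(C)[C@@H]1COc1ccc2ccc(=O)oc2c1 | intermediate
21 | (2S,3S,5S,9R,10R)-2,3-(isopropylidenedioxy)-11-[(2-oxo-2H-chromen-7-yl)oxy]-12-nordrim-6-en-8-one | O=C1C=C[C@@H]2C(C)(C)[C@H](OC(C)(C)O3)[C@@H]3C[C@@]2(C)[C@@H]1COc1ccc2ccc(=O)oc2c1 | intermediate
22 | lithium C7=C8 enolate of the 6,7-dihydro ketone derived from 21 | [Li]OC1=CC[C@@H]2C(C)(C)[C@H](OC(C)(C)O3)[C@@H]3C[C@@]2(C)[C@@H]1COc1ccc2ccc(=O)oc2c1 | intermediate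
23 | (2S,3S,5S,9R,10R)-2,3-(isopropylidenedioxy)-11-[(2-oxo-2H-chromen-7-yl)oxy]-12-nordrim-7-en-8-yl trifluoromethanesulfonate | O=S(=O)(OC1=CC[C@@H]2C(C)(C)[C@H](OC(C)(C)O3)[C@@H]3C[C@@]2(C)[C@@H]1COc1ccc2ccc(=O)oc2c1)C(F)(F)F | intermediate
24 | (2S,3S,5S,9R,10R)-2,3-(isopropylidenedioxy)drim-7-en-11-yl 2-oxo-2H-chromen-7-yl ether | CC1=CC[C@@H]2C(C)(C)[C@H](OC(C)(C)O3)[C@@H]3C[C@@]2(C)[C@@H]1COc1ccc2ccc(=O)oc2c1 | intermediate
25 | 7-{[(1R,4aS,6S,7S,8aR)-6,7-dihydroxy-2,5,5,8a-tetramethyl-1,4,4a,5,6,7,8,8a-octahydronaphthalen-1-yl]methoxy}-2H-chromen-2-one | CC1=CC[C@@H]2C(C)(C)[C@H](O)[C@@H](O)C[C@@]2(C)[C@@H]1COc1ccc2ccc(=O)oc2c1 | target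

Total step count: 15
Longest linear sequence: 15 steps, from (S)-pantolactone 1 to 25

Steps most likely to fail

Step 11. The ring closure may be slow, because the diene terminus C10 is fully substituted and the tether forces the electronically less favoured orientation; oligomerisation of the nitroalkene, a 1,5-hydrogen shift within the diene, or exo closure to the cis-fused ring system could then compete. The fallback changes the dienophile to a phenyl vinyl sulfone, which does not oligomerise and tolerates long heating. It sets out from aldehyde 15: Horner–Wadsworth–Emmons olefination with diethyl [(phenylsulfonyl)methyl]phosphonate (LiCl, DBU, MeCN) should give the (E)-vinyl sulfone F1. Heating (toluene, 110–130 °C, BHT) should give, by the same intramolecular Diels–Alder mode, the sulfonyl enol ether F2. Aqueous oxalic acid and then DBU should hydrolyse the enol ether and expel benzenesulfinate from the β-sulfonyl ketone, which comes back to the route at enone 21.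

Step 12. The coumarin may be lost, either by ionisation of the vinylogous acetal C8(OEt)=C9–C11–OAr under acid or by retro-oxa-Michael cleavage of the β-aryloxy ketone under the base that expels nitrite. The fallback forms the C11–O bond after the enone instead of before it. From 19, hydrolysis (aq. HCl, THF) and DBU are pushed to full loss of nitrite and of the aryloxide, which should give the cross-conjugated exo-methylene dienone F3. Base-catalysed oxa-Michael addition of umbelliferone 11 (excess, Cs2CO3 cat., MeCN, rt) to the exocyclic methylene, with equilibration of C9 to the equatorial epimer, comes back to the route at enone 21.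

Step 13. Hydride may add 1,2 to the enone or attack the coumarin instead of adding in the conjugate sense, and O-sulfonylation of the boron-bound enolate may be slow. The fallback removes nitro by a radical path and sets the enolate by kinetic deprotonation. From 19, Bu3SnH/AIBN (toluene, 110 °C) should give the denitrated enol ether F4. Aqueous oxalic acid (THF, 0 °C) should then give the saturated ketone F5. KN(SiMe3)2 followed by PhNTf2 (THF, −78 °C) should deprotonate the less hindered C7 methylene and give triflate 23, where the route is rejoined.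

Further compounds
F1 | step 11 | 7-{[(2E)-4-{(4S,5S)-2,2-dimethyl-5-[(3E)-2-methyl-4-(phenylsulfonyl)but-3-en-2-yl]-1,3-dioxolan-4-yl}-2-(1-ethoxyethenyl)-3-methylbut-2-en-1-yl]oxy}-2H-chromen-2-one | O=S(=O)(/C=C/C(C)(C)[C@H](OC(C)(C)O1)[C@@H]1C/C(C)=C(/C(=C)OCC)COc1ccc2ccc(=O)oc2c1)c1ccccc1
F2 | step 11 | 8-ethoxy-2,3-(isopropylidenedioxy)-6-(phenylsulfonyl)-12-nordrim-8-en-11-yl 2-oxo-2H-chromen-7-yl ether (trans-fused; sulfonyl cis to H-5) | CCOC=1C[C@@H](S(=O)(=O)c4ccccc4)[C@@H]2C(C)(C)[C@H](OC(C)(C)O3)[C@@H]3C[C@@]2(C)C=1COc1ccc2ccc(=O)oc2c1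
F3 | step 12 | 2,3-(isopropylidenedioxy)-12-nordrima-6,9(11)-dien-8-one (exo-methylene dienone) | O=C1C=C[C@@H]2C(C)(C)[C@H](OC(C)(C)O3)[C@@H]3C[C@@]2(C)C1=C
F4 | step 13 | 8-ethoxy-2,3-(isopropylidenedioxy)-12-nordrim-8-en-11-yl 2-oxo-2H-chromen-7-yl ether | CCOC=1CC[C@@H]2C(C)(C)[C@H](OC(C)(C)O3)[C@@H]3C[C@@]2(C)C=1COc1ccc2ccc(=O)oc2c1
F5 | step 13 | (2S,3S,5S,9R,10R)-2,3-(isopropylidenedioxy)-11-[(2-oxo-2H-chromen-7-yl)oxy]-12-nordriman-8-one | O=C1CC[C@@H]2C(C)(C)[C@H](OC(C)(C)O3)[C@@H]3C[C@@]2(C)[C@@H]1COc1ccc2ccc(=O)oc2c1
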